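**Plan**

Oxolane numbering: O1, C2 (4-hydroxy-3-methoxyphenyl), C3, C4, C5 (3-hydroxy-4,5-dimethoxyphenyl). The target is (2S,3S,4R,5R), that is 2,3-trans, 3,4-cis, 4,5-trans.
Cuts, in retrosynthetic order: the two aryl O–benzyl bonds; the C5 configuration (benzylic equilibration); both methyl groups back to the CH2–O and C=O carbons of a γ-lactone ring cis-fused at C3–C4; the C4–C5 bond (key cut, opens the oxolane); the O1–C5 ether bond; the C2–C3 aldol bond.
Enabling feature: C5 is a CH bound to O1 and to the 3-hydroxy-4,5-dimethoxyphenyl ring, and it stands 1,5 to C4 along C4–C3–C2–O1–C5. The methyl groups on C3 and C4 are cis, so one lactone ring can hold both carbons and carry a carbene at C4.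
Forward order: C2–C3 (aldol), O1–C5 (etherification), lactone ring, oxolane ring (C–H insertion), lactone reduced away to two methyl groups, C5 equilibrated, phenols freed.
Stereochemistry: (S)-4-benzyloxazolidin-2-one sets C2 and C3 in a syn aldol, and the cis ring fusion relays C3 to C4. C5 forms endo under catalyst control and is turned exo by acid, because the trans,cis,trans array is the energy minimum once C3 and C4 are fixed.

Key step: step 10

Assumption: the insertion is taken to place the C5 aryl group endo (cis to the lactone carbonyl carbon), the usual kinetic outcome for a carbene held in a γ-lactone ring. The furofuranone and the three compounds after it are drawn that way, and C5 is set in step 14.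

Step 1
Reactants: 1 3-hydroxy-4,5-dimethoxybenzaldehyde
Product: 2 3-benzyloxy-4,5-dimethoxybenzaldehyde
Conditions: BnBr, K2CO3, DMF, rt
Reagents that add atoms: benzyl bromide, BrCc1ccccc1
Why: Williamson ether synthesis on the only acidic OH, in which the phenoxide displaces bromide (SN2) and the aldehyde is inert to carbonate.

Step 2
Reactants: 2 3-benzyloxy-4,5-dimethoxybenzaldehyde
Product: 3 (3-benzyloxy-4,5-dimethoxyphenyl)methanol
Conditions: NaBH4, MeOH, 0 °C
Reagents that add atoms: none
Why: Borohydride reduction of an aromatic aldehyde to the benzylic alcohol, which leaves the aryl ethers untouched.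

Step 3
Reactants: 3 (3-benzyloxy-4,5-dimethoxyphenyl)methanol
Product: 4 3-benzyloxy-4,5-dimethoxybenzyl 2,2,2-trichloroacetimidate
Conditions: Cl3CCN, DBU (cat.), CH2Cl2, 0 °C
Reagents that add atoms: trichloroacetonitrile, N#CC(Cl)(Cl)Cl
Why: Base-catalysed addition of the alcohol to the nitrile (trichloroacetimidate formation), run cold with the product used promptly because electron-rich benzylic imidates rearrange on storage.

Step 4
Reactants: 5 4-tert-butoxy-4-oxobutanoic acid (mono-tert-butyl succinate); 6 (S)-4-benzyloxazolidin-2-one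
Product: 8 tert-butyl 4-[(4S)-4-benzyl-2-oxooxazolidin-3-yl]-4-oxobutanoate, via mixed pivalic anhydride 7 (not isolated)
Conditions: PivCl, Et3N, THF, −20 °C; then LiCl, 6, −20 °C to rt
Reagents that add atoms: pivaloyl chloride, CC(C)(C)C(=O)Cl (its atoms are held only in 7, none in 8)
Why: Mixed-anhydride N-acylation of an oxazolidinone under LiCl/Et3N, where the nitrogen attacks the unhindered succinyl carbonyl of 7 and both the tert-butyl ester and the auxiliary stereocentre are untouched.

Step 5
Reactants: 8 tert-butyl 4-[(4S)-4-benzyl-2-oxooxazolidin-3-yl]-4-oxobutanoate; 9 4-benzyloxy-3-methoxybenzaldehyde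
Product: 12 tert-butyl (3S)-3-[(S)-(4-benzyloxy-3-methoxyphenyl)(hydroxy)methyl]-4-[(4S)-4-benzyl-2-oxooxazolidin-3-yl]-4-oxobutanoate (syn aldol), via Z dibutylboron enolate 10 (not isolated), via dibutylboron aldolate 11 (not isolated)
Conditions: Bu2BOTf, iPr2NEt, CH2Cl2, 0 °C; 9, −78 to 0 °C; pH 7 buffer, MeOH, H2O2, 0 °C
Reagents that add atoms: dibutylboron triflate, CCCCB(CCCC)OS(=O)(=O)C(F)(F)F (its atoms are held only in 10 and 11, none in 12)
Why: Evans syn aldol, in which only the imide-flanked CH2 is enolised to Z enolate 10, which adds to 9 through a Zimmerman–Traxler chair on the face away from the benzyl group of the (S)-auxiliary and so sets future C3 and C2 as (S,S)-syn, while the bulky tert-butyl ester keeps aldolate 11 from lactonising.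

Step 6
Reactants: 12 syn aldol; 4 3-benzyloxy-4,5-dimethoxybenzyl 2,2,2-trichloroacetimidate
Product: 13 tert-butyl (3S)-3-[(S)-(4-benzyloxy-3-methoxyphenyl)(3-benzyloxy-4,5-dimethoxybenzyloxy)methyl]-4-[(4S)-4-benzyl-2-oxooxazolidin-3-yl]-4-oxobutanoate
Conditions: TfOH (cat.), CH2Cl2–cyclohexane, −20 to 0 °C
Reagents that add atoms: none
Why: Acid-catalysed O-benzylation with a trichloroacetimidate, which has no base present to trigger retro-aldol cleavage, uses the basic imidate to buffer the acid, and never breaks the C2–O bond, so C2 keeps its configuration.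

Step 7
Reactants: 13 etherified imide
Product: 14 tert-butyl (3R)-3-[(S)-(4-benzyloxy-3-methoxyphenyl)(3-benzyloxy-4,5-dimethoxybenzyloxy)methyl]-4-hydroxybutanoate
Conditions: LiBH4, MeOH (1 equiv), THF, 0 °C
Reagents that add atoms: none
Why: Reductive removal of the Evans auxiliary, in which the imide carbonyl is far more electrophilic than the tert-butyl ester and no stereocentre is touched (the C3 descriptor changes only through CIP priorities).

Step 8
Reactants: 14 hydroxy tert-butyl ester
Product: 15 (4R)-4-[(S)-(4-benzyloxy-3-methoxyphenyl)(3-benzyloxy-4,5-dimethoxybenzyloxy)methyl]oxolan-2-one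
Conditions: KOtBu (cat.), THF, 0 °C
Reagents that add atoms: none
Why: Base-catalysed intramolecular transesterification (5-exo-trig lactonisation) in which the expelled tert-butoxide carries the chain, with acid avoided because the doubly benzylic C2–O1–C5 ether ionises easily.

Step 9
Reactants: 15 lactone
Product: 18 (4R)-3-diazo-4-[(S)-(4-benzyloxy-3-methoxyphenyl)(3-benzyloxy-4,5-dimethoxybenzyloxy)methyl]oxolan-2-one, via lithium enolate 16 (not isolated), via trifluoroacetyl lactone 17 (not isolated)
Conditions: LiHMDS, THF, −78 °C; CF3CO2CH2CF3, −78 °C; 5% HCl work-up; crude 17, 4-acetamidobenzenesulfonyl azide, Et3N, H2O (1 equiv), MeCN, rt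
Reagents that add atoms: 4-acetamidobenzenesulfonyl azide, CC(=O)Nc1ccc(cc1)S(=O)(=O)N=[N+]=[N-] (the two diazo nitrogens); 2,2,2-trifluoroethyl trifluoroacetate, FC(F)(F)COC(=O)C(F)(F)F (its atoms are held only in 17)
Why: Deacylative (detrifluoroacetylative) Regitz diazo transfer, where the transient trifluoroacetyl group activates the lactone α-carbon (future C4) for azide attack and then leaves on the sulfonamide, and C3 carries no β leaving group, so the enolate cannot eliminate.

Step 10
Reactants: 18 diazolactone
Product: 20 (3aR,4S,6S,6aR)-4-(4-benzyloxy-3-methoxyphenyl)-6-(3-benzyloxy-4,5-dimethoxyphenyl)tetrahydro-1H,3H-furo[3,4-c]furan-1-one (cis-fused 6,8-diaryl-3,7-dioxabicyclo[3.3.0]octan-2-one; C2 aryl exo; C5 aryl endo), via dirhodium carbene 19 (not isolated)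
Conditions: Rh2(OAc)4 (2 mol %), CH2Cl2, reflux, slow addition of 18, high dilution
Reagents that add atoms: none
Why: Rh2(OAc)4, a dimer of divalent rhodium, binds the diazo carbon of 18 and expels N2 to give the electrophilic carbene 19 at C4, whose empty p orbital engages one C5–H bond of the O1–CH2–aryl group in a concerted but asynchronous three-centre transition state (hydride-like H transfer running ahead of C4–C5 bond formation) that releases the catalyst. The closest known reaction type is this very one, the 1,5 C–H insertion of α-diazo-γ-butyrolactones into benzylic ether C–H bonds to give furofuranones. The oxolane ring O1–C2–C3–C4–C5 closes by C4–C5 bond formation through a cyclic array of five heavy atoms plus the migrating H, the 1,5 mode that dirhodium carbenes prefer over smaller or larger rings. C4 is set by the lactone ring, because the side chain on C3 reaches only its own face of the flat carbene-bearing lactone, so the new C4–C5 bond is cis to C3–C2, the bicycle is cis-fused and the two future methyl carbons are cis. C5 is set by the catalyst, because the dirhodium core and its acetate wall lie on the convex side of the forming bicycle, so the aryl group on C5 turns to the concave side and should end endo, cis to the lactone carbonyl carbon and trans to the exo aryl group that the syn aldol placed on C2; this kinetic result is reset in step 14. The step needs insertion to beat 1,2-hydride shift from C3–H, attack on the arene rings and carbene dimerisation, which is secured by the double activation of C5–H by O1 and by the aryl ring with its para methoxy group, by the short tether, and by slow addition at high dilution.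

Step 11
Reactants: 20 furofuranone
Product: 21 [(2S,3R,4S,5S)-2-(4-benzyloxy-3-methoxyphenyl)-5-(3-benzyloxy-4,5-dimethoxyphenyl)oxolane-3,4-diyl]dimethanol
Conditions: LiAlH4, THF, 0 °C to rt; Fieser work-up
Reagents that add atoms: none
Why: Hydride reduction of a γ-lactone to the 1,4-diol, which opens the temporary ring without touching any stereocentre, ether or benzyl group.

Step 12
Reactants: 21 diol
Product: 22 the bis(methanesulfonate) of 21, (2S,3R,4S,5S)
Conditions: MsCl (3 equiv), Et3N (4 equiv), CH2Cl2, −20 to 0 °C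
Reagents that add atoms: methanesulfonyl chloride, CS(=O)(=O)Cl
Why: Sulfonylation of two primary alcohols, run cold with excess reagent so that the second mesylation outruns intramolecular etherification of the monomesylate.

Step 13
Reactants: 22 bis(methanesulfonate)
Product: 23 (2S,3S,4R,5S)-2-(4-benzyloxy-3-methoxyphenyl)-5-(3-benzyloxy-4,5-dimethoxyphenyl)-3,4-dimethyloxolane (2,3-trans, 3,4-cis, 4,5-cis)
Conditions: LiEt3BH (6 equiv), THF, 0 °C to rt
Reagents that add atoms: none
Why: SN2 hydride displacement of primary sulfonates by LiEt3BH, a nucleophile strong enough to attack carbon rather than sulfur, which turns both lactone-derived carbons into the cis methyl groups.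

Step 14
Reactants: 23 C5-epimeric dimethyloxolane
Product: 24 (2S,3S,4R,5R)-2-(4-benzyloxy-3-methoxyphenyl)-5-(3-benzyloxy-4,5-dimethoxyphenyl)-3,4-dimethyloxolane (2,3-trans, 3,4-cis, 4,5-trans)
Conditions: BF3·OEt2 (0.3 equiv), CH2Cl2, −20 to 0 °C
Reagents that add atoms: none
Why: Lewis acid-promoted benzylic epimerisation, a known behaviour of 2,5-diaryloxolane lignans, in which BF3 on O1 lets C5–O1 ionise to a cation stabilised by the para methoxy group and rotation about C4–C5 with reclosure puts the aryl group trans to the C4 methyl group; since C3 and C4 cannot change and C2 already has its favoured trans arrangement, the equilibrium should drain to this one isomer whatever the C5 selectivity of step 10.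

Step 15
Reactants: 24 dibenzyl ether
Product: 25 (2S,3S,4R,5R)-2-(4-hydroxy-3-methoxyphenyl)-5-(3-hydroxy-4,5-dimethoxyphenyl)-3,4-dimethyloxolane (target)
Conditions: H2 (1 atm), 10% Pd/C, EtOAc, rt, stopped after uptake of 2 equiv
Reagents that add atoms: none
Why: Catalytic hydrogenolysis of aryl benzyl ethers, which are cleaved much faster than the hindered ring C–O bonds in a neutral, non-protic solvent, so all four stereocentres are kept.

**Compound list**

1 | 3-hydroxy-4,5-dimethoxybenzaldehyde | COc1cc(C=O)cc(O)c1OC | starting material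
2 | 3-benzyloxy-4,5-dimethoxybenzaldehyde | COc1cc(C=O)cc(OCc2ccccc2)c1OC | intermediate
3 | (3-benzyloxy-4,5-dimethoxyphenyl)methanol | COc1cc(CO)cc(OCc2ccccc2)c1OC | intermediate
4 | 3-benzyloxy-4,5-dimethoxybenzyl 2,2,2-trichloroacetimidate | COc1cc(COC(=N)C(Cl)(Cl)Cl)cc(OCc2ccccc2)c1OC | intermediate
5 | 4-tert-butoxy-4-oxobutanoic acid | CC(C)(C)OC(=O)CCC(=O)O | starting material
6 | (S)-4-benzyloxazolidin-2-one | O=C1N[C@@H](Cc2ccccc2)CO1 | starting material
7 | 4-tert-butoxy-4-oxobutanoic pivalic anhydride (not isolated) | CC(C)(C)OC(=O)CCC(=O)OC(=O)C(C)(C)C | intermediate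
8 | tert-butyl 4-[(4S)-4-benzyl-2-oxooxazolidin-3-yl]-4-oxobutanoate | CC(C)(C)OC(=O)CCC(=O)N1C(=O)OC[C@@H]1Cc1ccccc1 | intermediate
9 | 4-benzyloxy-3-methoxybenzaldehyde | COc1cc(C=O)ccc1OCc1ccccc1 | starting material
10 | Z dibutylboron enolate of 8 (not isolated) | CCCCB(CCCC)O/C(=C\CC(=O)OC(C)(C)C)N1C(=O)OC[C@@H]1Cc1ccccc1 | intermediate
11 | dibutylboron aldolate of 12 (not isolated) | COc1cc([C@@H](OB(CCCC)CCCC)[C@H](CC(=O)OC(C)(C)C)C(=O)N2C(=O)OC[C@@H]2Cc2ccccc2)ccc1OCc1ccccc1 | intermediate
12 | syn aldol, (3S), carbinol (S), auxiliary (4S) | COc1cc([C@@H](O)[C@H](CC(=O)OC(C)(C)C)C(=O)N2C(=O)OC[C@@H]2Cc2ccccc2)ccc1OCc1ccccc1 | intermediate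
13 | 3-benzyloxy-4,5-dimethoxybenzyl ether of 12 | COc1cc([C@@H](OCc2cc(OCc3ccccc3)c(OC)c(OC)c2)[C@H](CC(=O)OC(C)(C)C)C(=O)N2C(=O)OC[C@@H]2Cc2ccccc2)ccc1OCc1ccccc1 | intermediate
14 | hydroxy tert-butyl ester, (3R), ether carbon (S) | COc1cc([C@@H](OCc2cc(OCc3ccccc3)c(OC)c(OC)c2)[C@H](CC(=O)OC(C)(C)C)CO)ccc1OCc1ccccc1 | intermediate
15 | (4R)-4-[(S)-aryl(arylmethoxy)methyl]oxolan-2-one | COc1cc([C@H]([C@H]2COC(=O)C2)OCc2cc(OCc3ccccc3)c(OC)c(OC)c2)ccc1OCc1ccccc1 | intermediate
16 | lithium enolate of 15 (not isolated) | COc1cc([C@H]([C@H]2COC([O-])=C2)OCc2cc(OCc3ccccc3)c(OC)c(OC)c2)ccc1OCc1ccccc1.[Li+] | intermediate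
17 | 3-trifluoroacetyl derivative of 15, epimers and enol at the α-carbon (not isolated) | COc1cc([C@H]([C@H]2COC(=O)C2C(=O)C(F)(F)F)OCc2cc(OCc3ccccc3)c(OC)c(OC)c2)ccc1OCc1ccccc1 | intermediate
18 | (4R)-3-diazo-4-[(S)-(4-benzyloxy-3-methoxyphenyl)(3-benzyloxy-4,5-dimethoxybenzyloxy)methyl]oxolan-2-one | COc1cc([C@H]([C@H]2COC(=O)C2=[N+]=[N-])OCc2cc(OCc3ccccc3)c(OC)c(OC)c2)ccc1OCc1ccccc1 | intermediate
19 | Rh2(OAc)4 carbene at C4 (not isolated) | COc1cc([C@H]([C@H]2COC(=O)C2=[Rh+2][Rh+2])OCc2cc(OCc3ccccc3)c(OC)c(OC)c2)ccc1OCc1ccccc1.CC(=O)[O-].CC(=O)[O-].CC(=O)[O-].CC(=O)[O-] | intermediate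
20 | (3aR,4S,6S,6aR)-furofuranone, cis-fused, C2 aryl exo, C5 aryl endo | COc1cc([C@H]2O[C@H](c3cc(OCc4ccccc4)c(OC)c(OC)c3)[C@@H]3C(=O)OC[C@H]23)ccc1OCc1ccccc1 | intermediate
21 | (2S,3R,4S,5S)-3,4-bis(hydroxymethyl)oxolane | COc1cc([C@H]2O[C@H](c3cc(OCc4ccccc4)c(OC)c(OC)c3)[C@H](CO)[C@@H]2CO)ccc1OCc1ccccc1 | intermediate
22 | (2S,3R,4S,5S)-bis(methanesulfonate) | COc1cc([C@H]2O[C@H](c3cc(OCc4ccccc4)c(OC)c(OC)c3)[C@H](COS(C)(=O)=O)[C@@H]2COS(C)(=O)=O)ccc1OCc1ccccc1 | intermediate
23 | (2S,3S,4R,5S)-3,4-dimethyloxolane, dibenzyl ether, 4,5-cis | COc1cc([C@H]2O[C@H](c3cc(OCc4ccccc4)c(OC)c(OC)c3)[C@H](C)[C@@H]2C)ccc1OCc1ccccc1 | intermediate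
24 | (2S,3S,4R,5R)-3,4-dimethyloxolane, dibenzyl ether, trans,cis,trans | COc1cc([C@H]2O[C@@H](c3cc(OCc4ccccc4)c(OC)c(OC)c3)[C@H](C)[C@@H]2C)ccc1OCc1ccccc1 | intermediate
25 | CNP0022199.2, (2S,3S,4R,5R) | COc1cc([C@H]2O[C@@H](c3cc(O)c(OC)c(OC)c3)[C@H](C)[C@@H]2C)ccc1O | target

**Step count and risks**

Total step count: 15. Longest linear sequence: 13 (steps 1–3, then 6–15).

**Step 10.** 1,2-Hydride migration from C3–H to the carbene carbon, or attack of the carbene on one of the electron-rich arene rings, may outrun the insertion.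
- The fallback forms C4–C5 by an enolate aldol and closes the oxolane at O1–C5 instead. It sets out from 12, uses aldehyde 2, and returns at 20.
- TBSOTf/2,6-lutidine gives the silyl ether of the aldol F1. LiBH4/MeOH gives the silyloxy hydroxy ester F2, and catalytic KOtBu gives the silyloxy lactone F3.
- LiHMDS at −78 °C gives its lithium enolate F4, which adds to 2 to give the α-(aryl)hydroxymethyl lactone F5. Dess–Martin periodinane gives the α-aroyl lactone F6, in which C4 is configurationally labile.
- HF·pyridine frees the C2 hydroxyl, which can add to the ketone only in the cis-fused sense and gives the bicyclic hemiketal F7.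
- Et3SiH/BF3·OEt2 at −78 °C reduces the derived oxocarbenium ion from the convex face. This leaves the C5 aryl group endo and delivers 20.

**Step 14.** C5–O1 ionises less readily than C2–O1, because the para methoxy group on the C5 ring is twisted by its two ortho neighbours. Exposure to acid may therefore have to be long, and Friedel–Crafts ring closure of the opened C2 cation onto the C5 aryl ring may drain material irreversibly.
- The fallback replaces the cation by a radical: thiol-catalysed radical-chain epimerisation of 23 with (tBuO)3SiSH (cat.) and di-tert-butyl hyponitrite (cat.) in octane at 60 °C.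
- Reversible hydrogen-atom abstraction at the benzylic α-oxy C–H bonds equilibrates C5 (and C2) to the same trans,cis,trans minimum without any C–O cleavage.
- It sets out from 23, returns at 24, and makes no new compound.

**Step 6.** The acid may ionise the electron-rich benzylic carbinol, with loss of C2 configuration or ring closure onto the ester. The imidate may also rearrange before the hindered hydroxyl captures it.
- The fallback is a reductive etherification that needs neither 3 nor 4. It sets out from 12 and returns at 13.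
- TMSCl/imidazole gives the trimethylsilyl ether F8. With aldehyde 2, Et3SiH and catalytic TMSOTf in CH2Cl2 at −78 °C, an oxocarbenium ion forms at C5 and is reduced by the silane to 13.

**Further compounds**

F1 | step 10 | tert-butyldimethylsilyl ether of 12 | COc1cc([C@@H](O[Si](C)(C)C(C)(C)C)[C@H](CC(=O)OC(C)(C)C)C(=O)N2C(=O)OC[C@@H]2Cc2ccccc2)ccc1OCc1ccccc1
F2 | step 10 | tert-butyl (3R)-3-[(S)-(4-benzyloxy-3-methoxyphenyl)(tert-butyldimethylsilyloxy)methyl]-4-hydroxybutanoate | COc1cc([C@@H](O[Si](C)(C)C(C)(C)C)[C@H](CC(=O)OC(C)(C)C)CO)ccc1OCc1ccccc1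
F3 | step 10 | (4R)-4-[(S)-(4-benzyloxy-3-methoxyphenyl)(tert-butyldimethylsilyloxy)methyl]oxolan-2-one | COc1cc([C@H]([C@H]2COC(=O)C2)O[Si](C)(C)C(C)(C)C)ccc1OCc1ccccc1
F4 | step 10 | lithium enolate of F3 | COc1cc([C@H]([C@H]2COC([O-])=C2)O[Si](C)(C)C(C)(C)C)ccc1OCc1ccccc1.[Li+]
F5 | step 10 | 3-[(3-benzyloxy-4,5-dimethoxyphenyl)(hydroxy)methyl] derivative of F3, mixture at the two new centres | COc1cc([C@H]([C@H]2COC(=O)C2C(O)c2cc(OCc3ccccc3)c(OC)c(OC)c2)O[Si](C)(C)C(C)(C)C)ccc1OCc1ccccc1
F6 | step 10 | 3-(3-benzyloxy-4,5-dimethoxybenzoyl) derivative of F3, labile at the α-carbon | COc1cc([C@H]([C@H]2COC(=O)C2C(=O)c2cc(OCc3ccccc3)c(OC)c(OC)c2)O[Si](C)(C)C(C)(C)C)ccc1OCc1ccccc1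
F7 | step 10 | cis-fused 6-hydroxy hemiketal of the furofuranone, anomeric centre undefined | COc1cc([C@H]2OC(O)(c3cc(OCc4ccccc4)c(OC)c(OC)c3)[C@@H]3C(=O)OC[C@H]23)ccc1OCc1ccccc1
F0 | step 14 | none | none
F8 | step 6 | trimethylsilyl ether of 12 | COc1cc([C@@H](O[Si](C)(C)C)[C@H](CC(=O)OC(C)(C)C)C(=O)N2C(=O)OC[C@@H]2Cc2ccccc2)ccc1OCc1ccccc1
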